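**Plan**

- The target is read as a (2S)-5,7,8-trihydroxyflavanone. Ring A carries four oxygens (O1, 5-OH, 7-OH, 8-OH), one more than phloroacetophenone supplies. Ring B carries a 4′-OH with a CH2CH2C(CH3)=CH2 chain at C3′.
- Enabling feature: the 4′-oxygen, C4′, C3′ and the benzylic CH2 make up the O=C–C=CH2 unit of an o-quinone methide, and the remaining CH2–C(CH3)=CH2 is a methallyl unit. Joining O4′ to the substituted alkene carbon and placing SiMe3 on the terminal carbon gives a 2-methyl-2-(trimethylsilylmethyl)chroman in which both the phenol and the alkene lie dormant.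
- Retrosynthetic cuts, in order: (a) that temporary O–C bond; (b) the three O-benzyl bonds on ring A; (c) the C2–C1′ bond between ring C and ring B; (d) in the temporary chroman, the ArCH2–CH2 and O–C(quaternary) bonds; (e) the C8–O bond of ring A and the one-carbon unit (C2) of ring C.
- Forward: ring C is closed on phloroacetophenone, C8 is hydroxylated para to the 5-OH, and ring A is benzylated. Separately the temporary dihydropyran ring is closed by [4+2] addition and its bromide is converted into a boronic acid. The halves are joined at C2, the benzyl ethers are hydrogenolysed while the alkene is still latent, and the temporary ring is opened last.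
- Stereochemistry: C2 (S), the only stereocentre of the target, is set by the chiral diene on rhodium in the conjugate addition. The quaternary carbon of the temporary ring is racemic and returns to sp2 in the last step.

Key step: step 5

Assumption: the (S,S) enantiomer of the diene ligand in step 7 is taken to deliver the aryl group to the face of the chromone that gives 2S; should a trial addition show the opposite sense, the (R,R) diene is used and nothing else changes.

**Route**

Step 1
Reactants: 1 2′,4′,6′-trihydroxyacetophenone
Product: 3 5,7-dihydroxy-4H-chromen-4-one, via pyrylium perchlorate 2 (not isolated)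
Conditions: HC(OEt)3 (5 equiv), 70% aq. HClO4 (1.2 equiv), rt; then H2O, 100 °C
Reagents that add atoms: triethyl orthoformate CCOC(OCC)OCC
Why: Acid-mediated condensation of the acetyl methyl group with the orthoformate and ring closure through an ortho hydroxyl give the 4-ethoxybenzopyrylium salt, whose hydrolysis delivers the 2,3-unsubstituted chromone (orthoformate–perchloric acid chromone synthesis), and because the two ortho hydroxyls of 1 are equivalent only one chromone can form.

Step 2
Reactants: 3 5,7-dihydroxy-4H-chromen-4-one
Product: 4 7-(benzyloxy)-5-hydroxy-4H-chromen-4-one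
Conditions: BnBr (1.05 equiv), K2CO3 (1.2 equiv), acetone, reflux
Reagents that add atoms: benzyl bromide BrCc1ccccc1
Why: Williamson etherification should occur only at the acidic, non-chelated 7-OH, since the 5-OH is held in a hydrogen bond to the C4 carbonyl and is not alkylated by carbonate in acetone.

Step 3
Reactants: 4 7-(benzyloxy)-5-hydroxy-4H-chromen-4-one
Product: 6 7-(benzyloxy)-5,8-dihydroxy-4H-chromen-4-one, via aryl sulfate 5 (not isolated)
Conditions: K2S2O8 (1.2 equiv), aq. NaOH, pyridine, 0 → 20 °C; then aq. HCl, Na2SO3, 80 °C
Reagents that add atoms: potassium peroxodisulfate [K+].[K+].[O-]S(=O)(=O)OOS(=O)(=O)[O-]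
Why: In the Elbs persulfate oxidation the 5-phenoxide attacks the peroxide oxygen through its para carbon, and since C8 is the only free position para to that phenoxide the sulfate, and after acid hydrolysis the hydroxyl, should enter exactly where ring A of the target needs its fourth oxygen.

Step 4
Reactants: 6 7-(benzyloxy)-5,8-dihydroxy-4H-chromen-4-one
Product: 7 5,7,8-tris(benzyloxy)-4H-chromen-4-one
Conditions: BnBr (2.6 equiv), K2CO3 (3 equiv), DMF, 60 °C, argon
Reagents that add atoms: benzyl bromide BrCc1ccccc1
Why: Double Williamson etherification in a warm dipolar medium overcomes the hydrogen bond of the 5-OH, and capping both hydroxyls removes the oxidation-prone quinol and the acidic protons before the rhodium step.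

Step 5
Reactants: 8 5-bromo-2-hydroxybenzyl alcohol; 9 trimethyl(2-methylallyl)silane
Product: 11 6-bromo-2-methyl-2-[(trimethylsilyl)methyl]chromane (racemic), via o-quinone methide 10 (not isolated)
Conditions: 9 (6 equiv), PhMe, sealed tube, 170 °C
Reagents that add atoms: none
Why: Thermal loss of water from 8 gives the o-quinone methide 10, an electron-poor 1-oxadiene that is consumed as it forms by the large excess of the electron-rich 1,1-disubstituted alkene 9 in an inverse-electron-demand hetero-Diels–Alder reaction. The closest known reaction type is the [4+2] cycloaddition of thermally generated o-quinone methides with enol ethers, styrenes and 1,1-disubstituted alkenes, a class to which allylsilanes belong through their comparable π-nucleophilicity. The dihydropyran ring closes by a concerted but asynchronous [4π+2π] union: the exocyclic CH2 of 10 bonds first to the terminal =CH2 of 9 (new C4–C3 bond), then the carbonyl oxygen bonds to the tertiary carbon (new O1–C2 bond) and the arene is restored. The only new stereocentre is the quaternary C2 of the chroman; nothing controls it, it should form racemic, and this is accepted because the carbon becomes sp2 again in the last step. The step needs regioselectivity (oxygen to the substituted alkene carbon) and chemoselectivity for ring closure over loss of silicon or ene transfer; the first is secured by the polarisation of 9, whose internal carbon bears the methyl group and the β C–Si bond that stabilise positive charge, and the second by neutral thermal conditions in which no nucleophile is present to take silicon from carbon. Slow thermal generation keeps the concentration of 10 low, so that its self-condensation is outrun by the alkene present in excess.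

Step 6
Reactants: 11 6-bromo-2-methyl-2-[(trimethylsilyl)methyl]chromane
Product: 14 {2-methyl-2-[(trimethylsilyl)methyl]chroman-6-yl}boronic acid (racemic), via aryllithium 12 (not isolated), via lithium triisopropoxyborate 13 (not isolated)
Conditions: n-BuLi (1.1 equiv), THF, −78 °C; B(OiPr)3 (1.5 equiv), −78 → 0 °C; then aq. AcOH (pH 5)
Reagents that add atoms: triisopropyl borate CC(C)OB(OC(C)C)OC(C)C; water O
Why: Bromine–lithium exchange, capture by the borate and mild hydrolysis (lithiation–borylation) should proceed cleanly because the cyclic β-silyl ether offers the aryllithium neither an acidic proton nor a leaving group at −78 °C, and the weakly acidic work-up leaves the tertiary ether closed.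

Step 7
Reactants: 7 5,7,8-tris(benzyloxy)-4H-chromen-4-one; 14 {2-methyl-2-[(trimethylsilyl)methyl]chroman-6-yl}boronic acid
Product: 15 (2S)-5,7,8-tris(benzyloxy)-2-{2-methyl-2-[(trimethylsilyl)methyl]chroman-6-yl}chroman-4-one (pair of epimers at the chroman C2, both 2S at the flavanone)
Conditions: 14 (2 equiv), [RhCl(C2H4)2]2 (3 mol %), (S,S)-2,5-diphenylbicyclo[2.2.2]octa-2,5-diene (6.6 mol %), aq. KOH (20 mol %), PhMe/H2O, 40 °C
Reagents that add atoms: none
Why: In this rhodium-catalysed asymmetric 1,4-addition of an arylboronic acid to a chromone (Hayashi–Miyaura reaction) the aryl group passes from boron to monovalent rhodium, the chiral diene allows only one face of C2=C3 to insert into the Rh–aryl bond, which sets C2 as S, and protonation of the oxa-π-allyl rhodium species by water releases the flavanone, the remote racemic chroman carbon having no influence on the facial choice.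

Step 8
Reactants: 15 (2S)-5,7,8-tris(benzyloxy)-2-{2-methyl-2-[(trimethylsilyl)methyl]chroman-6-yl}chroman-4-one
Product: 16 (2S)-5,7,8-trihydroxy-2-{2-methyl-2-[(trimethylsilyl)methyl]chroman-6-yl}chroman-4-one (pair of epimers at the chroman C2)
Conditions: H2 (1 atm), 10% Pd/C, EtOAc/MeOH, rt, argon work-up
Reagents that add atoms: none
Why: Heterogeneous hydrogenolysis should remove the three aryl benzyl ethers without loss elsewhere, because the side-chain double bond is still stored in the saturated silyl chroman and the flavanone C2–O bond is cleaved far more slowly than O-benzyl groups, so C2 keeps its configuration.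

Step 9
Reactants: 16 (2S)-5,7,8-trihydroxy-2-{2-methyl-2-[(trimethylsilyl)methyl]chroman-6-yl}chroman-4-one
Product: 17 (2S)-5,7,8-trihydroxy-2-[4-hydroxy-3-(3-methylbut-3-en-1-yl)phenyl]chroman-4-one
Conditions: BF3·OEt2 (6 equiv), 2,6-di-tert-butyl-4-methylpyridine (4 equiv), CH2Cl2/MeCN, −40 → 0 °C; then H2O
Reagents that add atoms: none
Why: In this Lewis-acid-promoted Peterson-type β-elimination of a β-silyl ether, BF3 ionises the tertiary C–O bond, the developing cation is stabilised by the adjacent C–Si bond and loses silicon to fluoride, which frees the 4′-phenol and places the double bond only between the former chroman C2 and the CH2 that carried silicon, while the hindered pyridine takes up protons so that the new alkene is neither shifted nor re-closed and the flavanone C2 is left untouched.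

**Compound list**

1 | 2′,4′,6′-trihydroxyacetophenone | CC(=O)c1c(O)cc(O)cc1O | starting material
2 | 4-ethoxy-5,7-dihydroxychromenylium perchlorate | CCOc1cc[o+]c2cc(O)cc(O)c12.[O-]Cl(=O)(=O)=O | intermediate
3 | 5,7-dihydroxy-4H-chromen-4-one | O=c1ccoc2cc(O)cc(O)c12 | intermediate
4 | 7-(benzyloxy)-5-hydroxy-4H-chromen-4-one | O=c1ccoc2cc(OCc3ccccc3)cc(O)c12 | intermediate
5 | potassium 7-(benzyloxy)-5-hydroxy-4-oxo-4H-chromen-8-yl sulfate | O=c1ccoc2c(OS(=O)(=O)[O-])c(OCc3ccccc3)cc(O)c12.[K+] | intermediate
6 | 7-(benzyloxy)-5,8-dihydroxy-4H-chromen-4-one | O=c1ccoc2c(O)c(OCc3ccccc3)cc(O)c12 | intermediate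
7 | 5,7,8-tris(benzyloxy)-4H-chromen-4-one | O=c1ccoc2c(OCc3ccccc3)c(OCc3ccccc3)cc(OCc3ccccc3)c12 | intermediate
8 | 5-bromo-2-hydroxybenzyl alcohol | OCc1cc(Br)ccc1O | starting material
9 | trimethyl(2-methylallyl)silane | C=C(C)C[Si](C)(C)C | starting material
10 | 4-bromo-6-methylidenecyclohexa-2,4-dien-1-one (o-quinone methide) | C=C1C=C(Br)C=CC1=O | intermediate
11 | 6-bromo-2-methyl-2-[(trimethylsilyl)methyl]chromane, racemic | C[Si](C)(C)CC1(C)CCc2cc(Br)ccc2O1 | intermediate
12 | {2-methyl-2-[(trimethylsilyl)methyl]chroman-6-yl}lithium, racemic | C[Si](C)(C)CC1(C)CCc2cc([Li])ccc2O1 | intermediate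
13 | lithium triisopropoxy{2-methyl-2-[(trimethylsilyl)methyl]chroman-6-yl}borate, racemic | C[Si](C)(C)CC1(C)CCc2cc([B-](OC(C)C)(OC(C)C)OC(C)C)ccc2O1.[Li+] | intermediate
14 | {2-methyl-2-[(trimethylsilyl)methyl]chroman-6-yl}boronic acid, racemic | C[Si](C)(C)CC1(C)CCc2cc(B(O)O)ccc2O1 | intermediate
15 | (2S)-5,7,8-tris(benzyloxy)-2-{2-methyl-2-[(trimethylsilyl)methyl]chroman-6-yl}chroman-4-one, epimer pair at the chroman C2 | C[Si](C)(C)CC1(C)CCc2cc([C@@H]3CC(=O)c4c(OCc5ccccc5)cc(OCc5ccccc5)c(OCc5ccccc5)c4O3)ccc2O1 | intermediate
16 | (2S)-5,7,8-trihydroxy-2-{2-methyl-2-[(trimethylsilyl)methyl]chroman-6-yl}chroman-4-one, epimer pair at the chroman C2 | C[Si](C)(C)CC1(C)CCc2cc([C@@H]3CC(=O)c4c(O)cc(O)c(O)c4O3)ccc2O1 | intermediate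
17 | (2S)-5,7,8-trihydroxy-2-[4-hydroxy-3-(3-methylbut-3-en-1-yl)phenyl]chroman-4-one | C=C(C)CCc1cc([C@@H]2CC(=O)c3c(O)cc(O)c(O)c3O2)ccc1O | target

**Count and risks**

Total steps: 9. Longest linear sequence: 7 steps (1 → 3 → 4 → 6 → 7 → 15 → 16 → 17; steps 1, 2, 3, 4, 7, 8, 9). The ring B arm (steps 5 and 6) joins at step 7.

Steps most likely to fail:

Step 9. Protons released when BF3 binds the four phenols may protonate the new 1,1-disubstituted alkene, which would lead to migration of the double bond or to re-closure onto the 4′-oxygen. Acid may also open and re-close the flavanone ring, with loss of configuration at C2 and migration of the ring A oxygen pattern. The fallback removes all protons before the ring is opened. It sets out from 16, which is silylated with N,O-bis(trimethylsilyl)acetamide in MeCN to (2S)-2-{2-methyl-2-[(trimethylsilyl)methyl]chroman-6-yl}-5,7,8-tris(trimethylsilyloxy)chroman-4-one F1. A catalytic amount of trimethylsilyl triflate in CH2Cl2 at −78 °C should then ionise the tertiary ether, and the silicon leaving carbon is passed to the aryloxide, so that the opening is catalytic in silyl cation. This should give (2S)-2-[3-(3-methylbut-3-en-1-yl)-4-(trimethylsilyloxy)phenyl]-5,7,8-tris(trimethylsilyloxy)chroman-4-one F2. Methanolysis of the four aryl silyl ethers (MeOH, trace AcOH, 0 °C) returns to the route at 17.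

Step 3. Sulfation at C8 is slow, and during it hydroxide may add to C2 of the chromone and open the pyranone ring with loss of formate; the electron-rich phenoxide may also be over-oxidised. The fallback moves the oxidation to near-neutral pH. It sets out from 4, which is oxidised with (KSO3)2NO in KH2PO4-buffered aqueous acetone to the para-quinone 7-(benzyloxy)-4H-chromene-4,5,8-trione F3. Reduction with Na2S2O4 in EtOAc/H2O gives the quinol and comes back to the route at 6.

Step 5. At 170 °C the o-quinone methide may condense with itself or with unreacted 8 faster than it is trapped, and the allylsilane may slowly lose silicon to the phenol. The fallback generates the same o-quinone methide at low temperature under anionic conditions. It sets out from 8, whose phenol is acylated selectively (Boc2O, i-Pr2NEt, cat. DMAP, CH2Cl2, 0 °C) to tert-butyl [4-bromo-2-(hydroxymethyl)phenyl] carbonate F4. Deprotonation of the benzylic alcohol with t-BuMgCl in Et2O at −78 °C in the presence of 9 (4 equiv) should trigger O-to-O transfer of the carbonate and its departure as tert-butyl carbonate. The magnesium-bound o-quinone methide 10 is then trapped by 9 on warming, and the route is rejoined at 11.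

**Further compounds**

F1 | step 9 | (2S)-2-{2-methyl-2-[(trimethylsilyl)methyl]chroman-6-yl}-5,7,8-tris(trimethylsilyloxy)chroman-4-one | C[Si](C)(C)CC1(C)CCc2cc([C@@H]3CC(=O)c4c(O[Si](C)(C)C)cc(O[Si](C)(C)C)c(O[Si](C)(C)C)c4O3)ccc2O1
F2 | step 9 | (2S)-2-[3-(3-methylbut-3-en-1-yl)-4-(trimethylsilyloxy)phenyl]-5,7,8-tris(trimethylsilyloxy)chroman-4-one | C=C(C)CCc1cc([C@@H]2CC(=O)c3c(O[Si](C)(C)C)cc(O[Si](C)(C)C)c(O[Si](C)(C)C)c3O2)ccc1O[Si](C)(C)C
F3 | step 3 | 7-(benzyloxy)-4H-chromene-4,5,8-trione | O=C1C=COC2=C1C(=O)C=C(OCc1ccccc1)C2=O
F4 | step 5 | tert-butyl [4-bromo-2-(hydroxymethyl)phenyl] carbonate | CC(C)(C)OC(=O)Oc1ccc(Br)cc1CO
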